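The hydroazulene is numbered as azulene (C1 side chain, C3a methyl, C5 acetate, C6 methylidene). The route rests on disconnecting C3a–C8a and C1–C2. The precursor is a 2-methoxytetrahydropyran built from C2, C3, C3a, C4, C5 and the C5 oxygen; it carries a tertiary oxalate at C3a and, on C5, the C6–C8 chain ending in an enone. The key step uses this 1,3-relation of O-5 and C3a: the C3a radical adds across the pyran to the enone, closing the seven-membered ring and fixing C3a and C8a; acetal opening and aldol condensation then close the five-membered ring. One catalytic stereocentre (C5) relays the ring stereochemistry.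

Key step: step 7

Remark: C-numbers in the Why lines are those of the azulene core of the target. The anomeric and carbinol configurations of pyrans 4–11 are erased in step 7; the expected major isomers are drawn.

Step 1
Reactants: 1 Danishefsky's diene [(E)-1-methoxy-3-(trimethylsilyloxy)buta-1,3-diene]; 2 ethyl glyoxylate
Product: 4 ethyl (2S,6S)-6-methoxy-4-oxooxane-2-carboxylate, via silyl enol ether cycloadduct 3 (not isolated)
Conditions: Cu(OTf)2 (10 mol %), (S,S)-t-Bu-box [2,2'-isopropylidenebis((4S)-4-tert-butyl-2-oxazoline)] (11 mol %), CH2Cl2, −78 °C; then MeOH, PPTS (cat.), rt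
Reagents that add atoms: methanol CO
Why: Catalytic asymmetric hetero-Diels–Alder reaction on the two-point-chelated glyoxylate sets the future C5 stereocentre (same facial bias as this catalyst shows in glyoxylate ene reactions), and acidic methanolysis of the silyl enol ether keeps the acetal and equilibrates it to the axial (trans) anomer.

Step 2
Reactants: 4 ethyl (2S,6S)-6-methoxy-4-oxooxane-2-carboxylate
Product: 5 ethyl (2S,4R,6S)-4-hydroxy-6-methoxy-4-methyloxane-2-carboxylate
Conditions: MeMgBr (1.1 equiv), CeCl3, THF, −78 °C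
Reagents that add atoms: methylmagnesium bromide C[Mg]Br
Why: Cerium-assisted Grignard 1,2-addition is faster at the ketone than at the ester and avoids β-elimination of the acetal oxygen; equatorial attack anti to the axial methoxy group gives the axial carbinol, whose configuration is lost later.

Step 3
Reactants: 5 ethyl (2S,4R,6S)-4-hydroxy-6-methoxy-4-methyloxane-2-carboxylate
Product: 7 1-[(2S,4R,6S)-4-hydroxy-6-methoxy-4-methyloxan-2-yl]pent-4-en-1-one, via Weinreb amide 6 (not isolated)
Conditions: MeNH(OMe)·HCl, i-PrMgCl, THF, −20 °C; then CH2=CHCH2CH2MgBr, −20 to 0 °C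
Reagents that add atoms: but-3-enylmagnesium bromide C=CCC[Mg]Br
Why: Weinreb ketone synthesis in one flask, the chelated tetrahedral intermediate preventing double addition and the tertiary alcohol riding through as its magnesium alkoxide.

Step 4
Reactants: 7 1-[(2S,4R,6S)-4-hydroxy-6-methoxy-4-methyloxan-2-yl]pent-4-en-1-one
Product: 8 (2S,4R,6S)-2-(hexa-1,5-dien-2-yl)-6-methoxy-4-methyloxan-4-ol
Conditions: Ph3PCH3Br, KOt-Bu, THF, 0 °C
Reagents that add atoms: methyltriphenylphosphonium bromide C[P+](c1ccccc1)(c1ccccc1)c1ccccc1.[Br-]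
Why: Wittig methylenation installs the future C6 methylidene; a short reaction at 0 °C limits epimerisation of the adjacent oxygen-bearing stereocentre.

Step 5
Reactants: 8 (2S,4R,6S)-2-(hexa-1,5-dien-2-yl)-6-methoxy-4-methyloxan-4-ol
Product: 9 (3E)-7-[(2S,4R,6S)-4-hydroxy-6-methoxy-4-methyloxan-2-yl]octa-3,7-dien-2-one
Conditions: methyl vinyl ketone (5 equiv), second-generation Hoveyda–Grubbs catalyst (5 mol %), CH2Cl2, 40 °C
Reagents that add atoms: methyl vinyl ketone CC(=O)C=C
Why: Olefin cross-metathesis of the monosubstituted alkene with an electron-poor partner is E-selective, and the hindered 1,1-disubstituted alkene should not take part.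

Step 6
Reactants: 9 (3E)-7-[(2S,4R,6S)-4-hydroxy-6-methoxy-4-methyloxan-2-yl]octa-3,7-dien-2-one
Product: 11 cesium 2-{[(2S,4R,6S)-6-methoxy-4-methyl-2-[(5E)-7-oxoocta-1,5-dien-2-yl]oxan-4-yl]oxy}-2-oxoacetate, via methyl oxalate diester 10 (not isolated)
Conditions: ClCOCO2Me, Et3N, DMAP (cat.), CH2Cl2, 0 °C; then CsOH·H2O (1.0 equiv), THF/H2O, 0 °C
Reagents that add atoms: methyl chlorooxoacetate COC(=O)C(Cl)=O; cesium hydroxide [Cs+].[OH-]
Why: Acylation of the tertiary alcohol followed by selective saponification of the far more electrophilic methyl oxalate ester should give the stable cesium oxalate that serves as radical precursor.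

Step 7
Reactants: 11 cesium 2-{[(2S,4R,6S)-6-methoxy-4-methyl-2-[(5E)-7-oxoocta-1,5-dien-2-yl]oxan-4-yl]oxy}-2-oxoacetate
Product: 14 1-[(3aR,5S,8aR)-5-hydroxy-3a-methyl-6-methylidene-3,3a,4,5,6,7,8,8a-octahydroazulen-1-yl]ethan-1-one, via bridged keto acetal 12 (not isolated), via bridged keto lactol 13 (not isolated)
Conditions: Ir[dF(CF3)ppy]2(dtbbpy)PF6 (2 mol %), DME/DMF 3:1 (0.01 M), H2O (10 equiv), blue LEDs, 60 °C; then 1 M HCl, rt; then KOH, MeOH, 40 °C (one flask)
Reagents that add atoms: none
Why: The excited photocatalyst oxidises the oxalate, two CO2 are lost and the tertiary pyranyl radical (C3a) adds 7-exo-trig to the enone β-carbon (C8a); reduction of the α-keto radical and protonation give 12, the known decarboxylative tertiary-oxalate Giese addition with radical–polar crossover, here intramolecular. Acid then opens the acetal bridge (12 to 13) and base makes the C1 enolate add to the unmasked C2 aldehyde in a 5-(enolexo)-exo-trig aldol closure followed by dehydration, the known cyclopentene annulation of 1,6-keto aldehydes. The seven-membered ring is thus closed by radical addition and the five-membered ring by aldol condensation, while the pyran is lost and its oxygen becomes the free C5 hydroxyl. C3a is controlled by the bridge: C5 and the radical carbon are 1,3 on the pyran chair, so the chain on C5 can reach only the axial face cis to it, which puts C3 and O-5 on one side of the new ring and CH3-3a on the other. C8a is controlled by the same bicyclic transition state: the tether must pass outside the pyran because the inside is blocked by the axial anomeric hydrogen, so the acyl-bearing alkene carbon can sit only beside the equatorial methyl group and H-8a ends up anti to CH3-3a (trans fusion). The step needs cyclisation to outrun hydrogen abstraction by the radical (high dilution, activated acceptor, no fast hydrogen donor) and needs the aldol to join the ketone α-CH2 to the aldehyde carbon, the only mode that ends in irreversible dehydration to a conjugated five-membered enone.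

Step 8
Reactants: 14 1-[(3aR,5S,8aR)-5-hydroxy-3a-methyl-6-methylidene-3,3a,4,5,6,7,8,8a-octahydroazulen-1-yl]ethan-1-one
Product: 15 1-[(1S,3aR,5S,8aS)-5-hydroxy-3a-methyl-6-methylidenedecahydroazulen-1-yl]ethan-1-one
Conditions: Li (3 equiv), NH3(l)/THF, t-BuOH (1 equiv), −78 °C, 10 min; then solid NH4Cl
Reagents that add atoms: none
Why: Dissolving-metal (Birch-type) 1,4-reduction touches only the conjugated C1=C2 bond (isolated alkenes and the allylic alkoxide are inert), and kinetic protonation of the enolate at C1 on quench should occur on the α-face, anti to CH3-3a and C8, leaving the acetyl group β.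

Step 9
Reactants: 16 (S)-3-hydroxydihydrofuran-2(3H)-one [(S)-α-hydroxy-γ-butyrolactone]
Product: 17 (S)-3,5-dihydroxypentan-2-one (present mainly as its cyclic hemiketal)
Conditions: MeLi (2.2 equiv), THF, −78 °C; then NH4Cl (aq)
Reagents that add atoms: methyllithium [Li]C
Why: Organolithium addition to the lactone alkoxide stops at the tetrahedral dianion, so the methyl ketone should be obtained after work-up without over-addition or loss of the α-stereocentre.

Step 10
Reactants: 17 (S)-3,5-dihydroxypentan-2-one
Product: 18 (S)-2-methylpent-1-ene-3,5-diol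
Conditions: Ph3PCH3Br (3.5 equiv), KOt-Bu (3.4 equiv), THF, 0 °C to rt
Reagents that add atoms: methyltriphenylphosphonium bromide C[P+](c1ccccc1)(c1ccccc1)c1ccccc1.[Br-]
Why: Wittig methylenation of the ketone released from the hemiketal; the α-carbon bears an alkoxide under the conditions, which suppresses enolisation and racemisation.

Step 11
Reactants: 18 (S)-2-methylpent-1-ene-3,5-diol
Product: 19 (S)-5-iodo-2-methylpent-1-en-3-ol
Conditions: I2 (1.05 equiv), PPh3, imidazole, CH2Cl2, −20 to 0 °C
Reagents that add atoms: iodine II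
Why: Appel-type iodination is selective for the unhindered primary hydroxyl over the secondary allylic one.

Step 12
Reactants: 15 1-[(1S,3aR,5S,8aS)-5-hydroxy-3a-methyl-6-methylidenedecahydroazulen-1-yl]ethan-1-one; 19 (S)-5-iodo-2-methylpent-1-en-3-ol
Product: 21 (1S,3aR,5S,8aS)-1-[(2S,5S)-2,5-dihydroxy-6-methylhept-6-en-2-yl]-3a-methyl-6-methylidenedecahydroazulen-5-ol, via dilithio reagent 20 (not isolated)
Conditions: 19 (3 equiv), t-BuLi (9.3 equiv), Et2O, −78 °C; CeCl3, THF, −78 °C; then 15, −78 °C; NH4Cl (aq)
Reagents that add atoms: none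
Why: Iodine–lithium exchange on the lithium alkoxide gives a γ-oxido alkyllithium whose organocerium form adds to the methyl ketone with little enolisation; Felkin–Anh attack anti to C8a with the nucleophile passing H-1 should give the (2S)-carbinol, the sense known for organometallic additions to 17β-acetyl steroids.

Step 13
Reactants: 21 (1S,3aR,5S,8aS)-1-[(2S,5S)-2,5-dihydroxy-6-methylhept-6-en-2-yl]-3a-methyl-6-methylidenedecahydroazulen-5-ol
Product: 22 (1S,3aR,5S,8aS)-1-[(2S,5S)-5-acetoxy-2-hydroxy-6-methylhept-6-en-2-yl]-3a-methyl-6-methylidenedecahydroazulen-5-yl acetate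
Conditions: Ac2O (2.5 equiv), pyridine, DMAP (cat.), CH2Cl2, 0 °C to rt
Reagents that add atoms: acetic anhydride CC(=O)OC(C)=O
Why: Standard acylation esterifies both secondary allylic alcohols while the hindered tertiary alcohol should stay free.

Compound list
1 | (E)-1-methoxy-3-(trimethylsilyloxy)buta-1,3-diene | CO/C=C/C(=C)O[Si](C)(C)C | starting material
2 | ethyl glyoxylate | CCOC(=O)C=O | starting material
3 | ethyl (2S,6R)-6-methoxy-4-(trimethylsilyloxy)-3,6-dihydro-2H-pyran-2-carboxylate (cis cycloadduct) | CCOC(=O)[C@@H]1CC(O[Si](C)(C)C)=C[C@H](OC)O1 | intermediate (not isolated)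
4 | ethyl (2S,6S)-6-methoxy-4-oxooxane-2-carboxylate (methoxy axial, trans to ester) | CCOC(=O)[C@@H]1CC(=O)C[C@@H](OC)O1 | intermediate
5 | ethyl (2S,4R,6S)-4-hydroxy-6-methoxy-4-methyloxane-2-carboxylate (hydroxyl cis to methoxy) | CCOC(=O)[C@@H]1C[C@@](C)(O)C[C@@H](OC)O1 | intermediate
6 | (2S,4R,6S)-4-hydroxy-N,6-dimethoxy-N,4-dimethyloxane-2-carboxamide | CON(C)C(=O)[C@@H]1C[C@@](C)(O)C[C@@H](OC)O1 | intermediate (not isolated)
7 | 1-[(2S,4R,6S)-4-hydroxy-6-methoxy-4-methyloxan-2-yl]pent-4-en-1-one | C=CCCC(=O)[C@@H]1C[C@@](C)(O)C[C@@H](OC)O1 | intermediate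
8 | (2S,4R,6S)-2-(hexa-1,5-dien-2-yl)-6-methoxy-4-methyloxan-4-ol | C=CCCC(=C)[C@@H]1C[C@@](C)(O)C[C@@H](OC)O1 | intermediate
9 | (3E)-7-[(2S,4R,6S)-4-hydroxy-6-methoxy-4-methyloxan-2-yl]octa-3,7-dien-2-one | CC(=O)/C=C/CCC(=C)[C@@H]1C[C@@](C)(O)C[C@@H](OC)O1 | intermediate
10 | methyl (2S,4R,6S)-6-methoxy-4-methyl-2-[(5E)-7-oxoocta-1,5-dien-2-yl]oxan-4-yl oxalate | CC(=O)/C=C/CCC(=C)[C@@H]1C[C@@](C)(OC(=O)C(=O)OC)C[C@@H](OC)O1 | intermediate (not isolated)
11 | cesium 2-{[(2S,4R,6S)-6-methoxy-4-methyl-2-[(5E)-7-oxoocta-1,5-dien-2-yl]oxan-4-yl]oxy}-2-oxoacetate | CC(=O)/C=C/CCC(=C)[C@@H]1C[C@@](C)(OC(=O)C(=O)[O-])C[C@@H](OC)O1.[Cs+] | intermediate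
12 | 1-[8-methoxy-1-methyl-5-methylidene-7-oxabicyclo[4.3.1]decan-2-yl]propan-2-one (methyl and acetonyl cis on the carbocycle, O–C–C bridge on the opposite face) | CC(=O)C[C@@H]1CCC(=C)[C@@H]2C[C@@]1(C)C[C@@H](OC)O2 | intermediate (not isolated)
13 | 1-[8-hydroxy-1-methyl-5-methylidene-7-oxabicyclo[4.3.1]decan-2-yl]propan-2-one (same relative configuration as 12) | CC(=O)C[C@@H]1CCC(=C)[C@@H]2C[C@@]1(C)C[C@@H](O)O2 | intermediate (not isolated)
14 | 1-[(3aR,5S,8aR)-5-hydroxy-3a-methyl-6-methylidene-3,3a,4,5,6,7,8,8a-octahydroazulen-1-yl]ethan-1-one (trans-fused) | CC(=O)C1=CC[C@]2(C)C[C@H](O)C(=C)CC[C@@H]12 | intermediate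
15 | 1-[(1S,3aR,5S,8aS)-5-hydroxy-3a-methyl-6-methylidenedecahydroazulen-1-yl]ethan-1-one | CC(=O)[C@H]1CC[C@]2(C)C[C@H](O)C(=C)CC[C@@H]12 | intermediate
16 | (S)-3-hydroxydihydrofuran-2(3H)-one | O=C1OCC[C@@H]1O | starting material
17 | (S)-3,5-dihydroxypentan-2-one | CC(=O)[C@H](CCO)O | intermediate
18 | (S)-2-methylpent-1-ene-3,5-diol | C=C(C)[C@H](CCO)O | intermediate
19 | (S)-5-iodo-2-methylpent-1-en-3-ol | C=C(C)[C@H](CCI)O | intermediate
20 | lithium (S)-5-lithio-2-methylpent-1-en-3-olate | C=C(C)[C@H](CC[Li])O[Li] | intermediate (not isolated)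
21 | (1S,3aR,5S,8aS)-1-[(2S,5S)-2,5-dihydroxy-6-methylhept-6-en-2-yl]-3a-methyl-6-methylidenedecahydroazulen-5-ol | C=C(C)[C@H](CC[C@](C)(O)[C@H]1CC[C@]2(C)C[C@H](O)C(=C)CC[C@@H]12)O | intermediate
22 | (1S,3aR,5S,8aS)-1-[(2S,5S)-5-acetoxy-2-hydroxy-6-methylhept-6-en-2-yl]-3a-methyl-6-methylidenedecahydroazulen-5-yl acetate | C=C(C)[C@H](CC[C@](C)(O)[C@H]1CC[C@]2(C)C[C@H](OC(C)=O)C(=C)CC[C@@H]12)OC(C)=O | target

Total step count: 13. Longest linear sequence: 10 (steps 1–8, 12, 13).

Steps most likely to fail

Step 7. The pyran must flip to the conformer with the C5 chain axial before the 7-exo addition, so ring closure may be slower than 1,5-hydrogen transfer from the allylic CH2 groups or simple loss of the radical. The fallback gives up the acetal bridge; it sets out from 8 and comes back at 14. Acid hydrolysis of the acetal gives lactol F1, and NaBH4 reduces it to triol F2. Et3SiCl and imidazole silylate the primary and secondary hydroxyls to give bis-silyl ether F3. Cross-metathesis with methyl vinyl ketone gives enone F4, and oxalate formation as in step 6 gives methyl oxalate F5 and cesium oxalate F6. The same photoredox conditions then close the seven-membered ring through an unbridged 7-exo transition state to give cycloheptane F7, together with its C3a epimer, which is removed by chromatography. Swern oxidation converts the primary silyl ether directly into aldehyde F8, KOH/MeOH effects the aldol condensation to silyl-protected enone F9, and HF·pyridine gives 14.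

Step 8. Protonation of the enolate may occur partly on the β-face, or the kinetic ketone may epimerise at C1 to the less hindered epimer during quench and evaporation of ammonia. The fallback separates reduction from protonation; it sets out from 14 and comes back at 15. Rhodium-catalysed 1,4-hydrosilylation (Et3SiH, RhCl(PPh3)3, benzene, 50 °C) gives the isolable bis-silyl compound F10 (silyl enol ether, C5 hydroxyl silylated as well, E/Z mixture). F10 is then cleaved at −78 °C with TBAF in the presence of a hindered phenol, so that the proton is delivered under defined kinetic conditions, giving 15.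

Step 12. The ketone may be enolised (with epimerisation at C1), and the γ-iodo alkoxide may cyclise or exchange incompletely. The facial selectivity at the new carbinol also rests on an acyclic model. The fallback uses a protected monolithium reagent; it sets out from 19 and 15 and comes back at 21. Et3SiCl and imidazole give silyl ether F11, t-BuLi (2 equiv) gives alkyllithium F12, and its CeCl3 adduct adds to 15 to give F13. Dilute HCl in THF removes the silyl group and gives 21.

Further compounds
F1 | step 7 | (4R,6S)-6-(hexa-1,5-dien-2-yl)-4-methyloxane-2,4-diol (lactol, anomers) | C=CCCC(=C)[C@@H]1C[C@@](C)(O)C[C@@H](O)O1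
F2 | step 7 | (5S)-3-methyl-6-methylidenedec-9-ene-1,3,5-triol (C3 as drawn) | OCC[C@](C)(O)C[C@H](O)C(=C)CCC=C
F3 | step 7 | 1,5-bis(triethylsilyl) ether of F2 | CC[Si](CC)(CC)OCC[C@](C)(O)C[C@H](O[Si](CC)(CC)CC)C(=C)CCC=C
F4 | step 7 | (3E,8S)-10-hydroxy-10-methyl-7-methylidene-8,12-bis(triethylsilyloxy)dodec-3-en-2-one | CC[Si](CC)(CC)OCC[C@](C)(O)C[C@H](O[Si](CC)(CC)CC)C(=C)CC/C=C/C(C)=O
F5 | step 7 | methyl oxalate diester of F4 | CC[Si](CC)(CC)OCC[C@](C)(OC(=O)C(=O)OC)C[C@H](O[Si](CC)(CC)CC)C(=C)CC/C=C/C(C)=O
F6 | step 7 | cesium oxalate of F4 | CC[Si](CC)(CC)OCC[C@](C)(OC(=O)C(=O)[O-])C[C@H](O[Si](CC)(CC)CC)C(=C)CC/C=C/C(C)=O.[Cs+]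
F7 | step 7 | 1-[2-methyl-5-methylidene-4-(triethylsilyloxy)-2-[2-(triethylsilyloxy)ethyl]cycloheptyl]propan-2-one (configuration as in the target) | CC(=O)C[C@@H]1CCC(=C)[C@@H](O[Si](CC)(CC)CC)C[C@@]1(C)CCO[Si](CC)(CC)CC
F8 | step 7 | 2-[1-methyl-4-methylidene-7-(2-oxopropyl)-3-(triethylsilyloxy)cycloheptyl]acetaldehyde | CC(=O)C[C@@H]1CCC(=C)[C@@H](O[Si](CC)(CC)CC)C[C@@]1(C)CC=O
F9 | step 7 | triethylsilyl ether of 14 | CC(=O)C1=CC[C@]2(C)C[C@H](O[Si](CC)(CC)CC)C(=C)CC[C@@H]12
F10 | step 8 | bis(triethylsilyl) compound: silyl enol ether of 15 with C5–O silylated | CC[Si](CC)(CC)OC(C)=C1CC[C@]2(C)C[C@H](O[Si](CC)(CC)CC)C(=C)CC[C@@H]12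
F11 | step 12 | (S)-triethyl[(5-iodo-2-methylpent-1-en-3-yl)oxy]silane | C=C(C)[C@H](CCI)O[Si](CC)(CC)CC
F12 | step 12 | (S)-[4-methyl-3-(triethylsilyloxy)pent-4-en-1-yl]lithium | C=C(C)[C@H](CC[Li])O[Si](CC)(CC)CC
F13 | step 12 | 5-O-triethylsilyl ether of 21 (side-chain secondary oxygen) | C=C(C)[C@H](CC[C@](C)(O)[C@H]1CC[C@]2(C)C[C@H](O)C(=C)CC[C@@H]12)O[Si](CC)(CC)CC
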